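Ring D (rings lettered A–G from the 2,4,6-trihydroxyphenyl end) is taken apart into a chromium carbene, an ynol ether and one carbonyl ligand. It is the only ring with five oxygens: D3–O and D6–O are para, and the ring C aryloxy group on D1 is the neighbour of D6. A Dötz benzannulation writes exactly this pattern. In one operation it forms D2–D3, D1–D6 and D5–D6, closes ring D and leaves D6–OH as the single free hydroxyl for ring E. Its precursors are the (Z)-1,2-dimethoxyvinyl(methoxy)carbene complex of Cr(CO)5 and the ethynyl ether of the finished A–B–C phenol. The other aryl ethers come from SNAr/Dakin cycles and two copper couplings.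

Key step: step 8

Remark on the design: in every ether of the chain the oxygen sits on a carbon flanked by two oxygens of the ring nearer to A and on an unhindered carbon of the next ring (D1 has one ortho neighbour). Each ether is therefore made from the hindered phenoxide and an unhindered electrophilic carbon. For the same reason the para oxygen of ring C carries rings B and A before the annulation, so nothing has to be unmasked or inverted in polarity afterwards.

Assumption: 2,4,6-trimethoxyphenol, 4-fluoro-2,6-dimethoxybenzaldehyde, 4-bromo-2,6-dimethoxyphenol, 3,4,5-trimethoxyphenylboronic acid and (Z)-1,2-dimethoxyethene are taken as catalogue chemicals. All seventeen hydroxyls travel as methyl ethers because ring D is born with three of them. Phenoxides are handled under argon.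

Step 1
Reactants: 1 2,4,6-trimethoxyphenol; 2 4-fluoro-2,6-dimethoxybenzaldehyde
Product: 3 2,6-dimethoxy-4-(2,4,6-trimethoxyphenoxy)benzaldehyde
Conditions: K2CO3, DMF, 110 °C, Ar
Reagents that add atoms: none
Why: Nucleophilic aromatic substitution (SNAr): the para formyl group activates the C–F carbon of 2, which has no ortho substituent, so the 2,6-disubstituted phenoxide of 1 should add and expel fluoride.

Step 2
Reactants: 3 2,6-dimethoxy-4-(2,4,6-trimethoxyphenoxy)benzaldehyde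
Product: 5 2,6-dimethoxy-4-(2,4,6-trimethoxyphenoxy)phenol, via aryl formate 4 (not isolated)
Conditions: mCPBA, CH2Cl2, 0 °C to rt; aq. Na2SO3 wash; then K2CO3 (cat.), MeOH, rt, Ar
Reagents that add atoms: mCPBA (3-chloroperoxybenzoic acid), OOC(=O)c1cccc(Cl)c1
Why: Dakin-type Baeyer–Villiger oxidation: the aryl group with two ortho and one para oxygen donor migrates in preference to hydrogen, and methanolysis of the formate should free the hindered ring B phenol.

Step 3
Reactants: 5 2,6-dimethoxy-4-(2,4,6-trimethoxyphenoxy)phenol; 2 4-fluoro-2,6-dimethoxybenzaldehyde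
Product: 6 4-[2,6-dimethoxy-4-(2,4,6-trimethoxyphenoxy)phenoxy]-2,6-dimethoxybenzaldehyde
Conditions: K2CO3, DMF, 110 °C, Ar
Reagents that add atoms: none
Why: The same SNAr as in step 1 joins the crowded ring B phenoxide to the unhindered, aldehyde-activated carbon that becomes C1 of ring C.

Step 4
Reactants: 6 4-[2,6-dimethoxy-4-(2,4,6-trimethoxyphenoxy)phenoxy]-2,6-dimethoxybenzaldehyde
Product: 8 4-[2,6-dimethoxy-4-(2,4,6-trimethoxyphenoxy)phenoxy]-2,6-dimethoxyphenol, via aryl formate 7 (not isolated)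
Conditions: mCPBA, CH2Cl2, 0 °C to rt; aq. Na2SO3 wash; then K2CO3 (cat.), MeOH, rt, Ar
Reagents that add atoms: mCPBA (3-chloroperoxybenzoic acid), OOC(=O)c1cccc(Cl)c1
Why: Dakin-type Baeyer–Villiger oxidation as in step 2 turns the formyl group into the ring C hydroxyl that will become the D1 oxygen; the other rings carry no free phenol and should resist one equivalent of peracid.

Step 5
Reactants: 8 4-[2,6-dimethoxy-4-(2,4,6-trimethoxyphenoxy)phenoxy]-2,6-dimethoxyphenol; 9 trichloroethylene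
Product: 11 2-{[(E)-1,2-dichloroethenyl]oxy}-5-[2,6-dimethoxy-4-(2,4,6-trimethoxyphenoxy)phenoxy]-1,3-dimethoxybenzene, via dichloroacetylene 10 (not isolated)
Conditions: K2CO3, DMF, 70 °C
Reagents that add atoms: none
Why: Base dehydrochlorinates trichloroethylene to dichloroacetylene, to which the phenoxide adds with anti protonation; this is the established preparation of (E)-1,2-dichlorovinyl aryl ethers.

Step 6
Reactants: 11 2-{[(E)-1,2-dichloroethenyl]oxy}-5-[2,6-dimethoxy-4-(2,4,6-trimethoxyphenoxy)phenoxy]-1,3-dimethoxybenzene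
Product: 14 5-[2,6-dimethoxy-4-(2,4,6-trimethoxyphenoxy)phenoxy]-2-(ethynyloxy)-1,3-dimethoxybenzene, via chloroethynyl ether 12 (not isolated), via lithium acetylide 13 (not isolated)
Conditions: n-BuLi (2.2 equiv), THF, −78 °C; then H2O in THF, −78 to 0 °C; used at once as a cold solution
Reagents that add atoms: none
Why: Dehydrochlorination followed by chlorine–lithium exchange is the standard conversion of 1,2-dichlorovinyl ethers into lithium alkoxyacetylides, and cold protonation should give the terminal ynol ether, which is not stored because such ethers do not keep.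

Step 7
Reactants: 15 (Z)-1,2-dimethoxyethene; 16 chromium hexacarbonyl, Cr(CO)6
Product: 19 pentacarbonyl{[(Z)-1,2-dimethoxyethenyl](methoxy)carbene}chromium, via vinyllithium 17 (not isolated), via lithium acylchromate 18 (not isolated)
Conditions: t-BuLi, THF, −78 °C; Cr(CO)6, −78 to 0 °C; then Me3OBF4, CH2Cl2, 0 °C
Reagents that add atoms: trimethyloxonium tetrafluoroborate, C[O+](C)C.F[B-](F)(F)F
Why: Fischer carbene synthesis: the enol ether is lithiated at a vinylic carbon next to oxygen with retention of the Z geometry, the vinyllithium adds to a CO ligand, and the acyl chromate is O-methylated by the oxonium salt.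

Step 8
Reactants: 14 5-[2,6-dimethoxy-4-(2,4,6-trimethoxyphenoxy)phenoxy]-2-(ethynyloxy)-1,3-dimethoxybenzene; 19 pentacarbonyl{[(Z)-1,2-dimethoxyethenyl](methoxy)carbene}chromium
Product: 21 6-{4-[2,6-dimethoxy-4-(2,4,6-trimethoxyphenoxy)phenoxy]-2,6-dimethoxyphenoxy}-2,3,4-trimethoxyphenol, via tricarbonylchromium arene complex 20 (not isolated)
Conditions: 19 (1.5 equiv), THF (degassed), 50 °C, Ar; then air, Et2O, rt
Reagents that add atoms: none
Why: Thermal loss of one CO from 19 opens a site for the ynol ether, which inserts into the Cr=C bond with its CH terminus (D2) bonding to the carbene carbon (D3); CO insertion then gives a chromium-bound dienylketene. Ring D is closed by 6π electrocyclisation of this ketene, the ketene carbon D6 bonding to the methoxy-bearing vinyl terminus D5, and the cyclohexadienone tautomerises to the phenol, held first as the Cr(CO)3 complex 20 and released by air. The closest known reaction type is the Dötz benzannulation of alkenyl(alkoxy)carbene complexes of zerovalent chromium with terminal alkynes and with alkynyl ethers. No stereocentre is formed. The step needs one regiochemistry of insertion, with the aryloxy carbon next to the new hydroxyl, and both the rule that the small alkyne substituent goes next to the carbene carbon and the polarisation of the ynol ether (nucleophilic CH carbon, electrophilic carbene carbon) point that way. Benzannulation over CO-free cyclisation is favoured by chromium, an alkenyl carbene and an ethereal solvent, and the Z geometry of 19 puts H, not OMe, on the inner side of D5 so that ring closure is not hindered.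

Step 9
Reactants: 21 6-{4-[2,6-dimethoxy-4-(2,4,6-trimethoxyphenoxy)phenoxy]-2,6-dimethoxyphenoxy}-2,3,4-trimethoxyphenol; 2 4-fluoro-2,6-dimethoxybenzaldehyde
Product: 22 4-(6-{4-[2,6-dimethoxy-4-(2,4,6-trimethoxyphenoxy)phenoxy]-2,6-dimethoxyphenoxy}-2,3,4-trimethoxyphenoxy)-2,6-dimethoxybenzaldehyde
Conditions: K2CO3, DMF, 110 °C, Ar
Reagents that add atoms: none
Why: SNAr of the D6 phenoxide, flanked by methoxy and aryloxy, on the unhindered aldehyde-activated C–F carbon (position 1 of ring E) makes the most crowded remaining ether without metal or oxidant.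

Step 10
Reactants: 22 4-(6-{4-[2,6-dimethoxy-4-(2,4,6-trimethoxyphenoxy)phenoxy]-2,6-dimethoxyphenoxy}-2,3,4-trimethoxyphenoxy)-2,6-dimethoxybenzaldehyde
Product: 24 4-(6-{4-[2,6-dimethoxy-4-(2,4,6-trimethoxyphenoxy)phenoxy]-2,6-dimethoxyphenoxy}-2,3,4-trimethoxyphenoxy)-2,6-dimethoxyphenol, via aryl formate 23 (not isolated)
Conditions: mCPBA (1.1 equiv), CH2Cl2, 0 °C; aq. Na2SO3 wash; then K2CO3 (cat.), MeOH, rt, Ar
Reagents that add atoms: mCPBA (3-chloroperoxybenzoic acid), OOC(=O)c1cccc(Cl)c1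
Why: Dakin-type Baeyer–Villiger oxidation of the electron-rich aldehyde is fast at 0 °C, so one equivalent of peracid should be consumed at the formyl group before the fully etherified ring D is attacked, and methanolysis frees the ring E hydroxyl at position 4.

Step 11
Reactants: 25 4-bromo-2,6-dimethoxyphenol; 26 (3,4,5-trimethoxyphenyl)boronic acid
Product: 27 5-(4-bromo-2,6-dimethoxyphenoxy)-1,2,3-trimethoxybenzene
Conditions: Cu(OAc)2 (50 mol%), pyridine, 4 Å MS, CH2Cl2, O2 (1 atm), rt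
Reagents that add atoms: none
Why: Chan–Lam coupling: copper-mediated oxidative O-arylation with an arylboronic acid runs at room temperature, accepts phenols with two ortho substituents and leaves the aryl bromide untouched.

Step 12
Reactants: 24 4-(6-{4-[2,6-dimethoxy-4-(2,4,6-trimethoxyphenoxy)phenoxy]-2,6-dimethoxyphenoxy}-2,3,4-trimethoxyphenoxy)-2,6-dimethoxyphenol; 27 5-(4-bromo-2,6-dimethoxyphenoxy)-1,2,3-trimethoxybenzene
Product: 28 heptadeca-O-methyl ether of the target (24 with its ring E oxygen at position 4 bonded to C1 of a 3,5-dimethoxy-4-(3,4,5-trimethoxyphenoxy)phenyl group, rings F and G)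
Conditions: CuI (10 mol%), picolinic acid (20 mol%), K3PO4, DMSO, 90 °C, Ar
Reagents that add atoms: none
Why: Ullmann-type diaryl ether synthesis: CuI with picolinic acid is known to couple 2,6-disubstituted phenols with aryl bromides that carry no ortho substituent, which is the situation at the brominated carbon of 27.

Step 13
Reactants: 28 heptadeca-O-methyl ether of the target
Product: 29 CNP0304148.0, the heptamer with seventeen free hydroxyls
Conditions: BBr3 (excess), CH2Cl2, −78 °C to rt; then H2O, 0 °C, Ar; Sephadex LH-20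
Reagents that add atoms: none
Why: Boron tribromide cleaves aryl methyl ethers by bromide attack on the O-methyl carbon of the borane adduct and leaves diaryl ether bonds intact, so hydrolysis should release all seventeen hydroxyls.

Compound list
1 | 2,4,6-trimethoxyphenol | COc1cc(OC)c(O)c(OC)c1 | starting material
2 | 4-fluoro-2,6-dimethoxybenzaldehyde | COc1cc(F)cc(OC)c1C=O | starting material
3 | 2,6-dimethoxy-4-(2,4,6-trimethoxyphenoxy)benzaldehyde | COc1cc(OC)c(Oc2cc(OC)c(C=O)c(OC)c2)c(OC)c1 | intermediate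
4 | 2,6-dimethoxy-4-(2,4,6-trimethoxyphenoxy)phenyl formate | COc1cc(OC)c(Oc2cc(OC)c(OC=O)c(OC)c2)c(OC)c1 | intermediate
5 | 2,6-dimethoxy-4-(2,4,6-trimethoxyphenoxy)phenol | COc1cc(OC)c(Oc2cc(OC)c(O)c(OC)c2)c(OC)c1 | intermediate
6 | 4-[2,6-dimethoxy-4-(2,4,6-trimethoxyphenoxy)phenoxy]-2,6-dimethoxybenzaldehyde | COc1cc(OC)c(Oc2cc(OC)c(Oc3cc(OC)c(C=O)c(OC)c3)c(OC)c2)c(OC)c1 | intermediate
7 | 4-[2,6-dimethoxy-4-(2,4,6-trimethoxyphenoxy)phenoxy]-2,6-dimethoxyphenyl formate | COc1cc(OC)c(Oc2cc(OC)c(Oc3cc(OC)c(OC=O)c(OC)c3)c(OC)c2)c(OC)c1 | intermediate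
8 | 4-[2,6-dimethoxy-4-(2,4,6-trimethoxyphenoxy)phenoxy]-2,6-dimethoxyphenol (A–B–C phenol) | COc1cc(OC)c(Oc2cc(OC)c(Oc3cc(OC)c(O)c(OC)c3)c(OC)c2)c(OC)c1 | intermediate
9 | trichloroethylene | ClC=C(Cl)Cl | starting material
10 | dichloroacetylene | ClC#CCl | intermediate
11 | 2-{[(E)-1,2-dichloroethenyl]oxy}-5-[2,6-dimethoxy-4-(2,4,6-trimethoxyphenoxy)phenoxy]-1,3-dimethoxybenzene | COc1cc(OC)c(Oc2cc(OC)c(Oc3cc(OC)c(O/C(Cl)=C\Cl)c(OC)c3)c(OC)c2)c(OC)c1 | intermediate
12 | 2-[(chloroethynyl)oxy]-5-[2,6-dimethoxy-4-(2,4,6-trimethoxyphenoxy)phenoxy]-1,3-dimethoxybenzene | COc1cc(OC)c(Oc2cc(OC)c(Oc3cc(OC)c(OC#CCl)c(OC)c3)c(OC)c2)c(OC)c1 | intermediate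
13 | [({4-[2,6-dimethoxy-4-(2,4,6-trimethoxyphenoxy)phenoxy]-2,6-dimethoxyphenyl}oxy)ethynyl]lithium | COc1cc(OC)c(Oc2cc(OC)c(Oc3cc(OC)c(OC#C[Li])c(OC)c3)c(OC)c2)c(OC)c1 | intermediate
14 | 5-[2,6-dimethoxy-4-(2,4,6-trimethoxyphenoxy)phenoxy]-2-(ethynyloxy)-1,3-dimethoxybenzene | COc1cc(OC)c(Oc2cc(OC)c(Oc3cc(OC)c(OC#C)c(OC)c3)c(OC)c2)c(OC)c1 | intermediate
15 | (Z)-1,2-dimethoxyethene | CO/C=C\OC | starting material
16 | chromium hexacarbonyl, Cr(CO)6 | O=C=[Cr](=C=O)(=C=O)(=C=O)(=C=O)=C=O | starting material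
17 | [(Z)-1,2-dimethoxyethenyl]lithium | CO/C=C(\OC)[Li] | intermediate
18 | lithium pentacarbonyl[(Z)-2,3-dimethoxyprop-2-enoyl]chromate | CO/C=C(\OC)C([O-])=[Cr](=C=O)(=C=O)(=C=O)(=C=O)=C=O.[Li+] | intermediate
19 | pentacarbonyl{[(Z)-1,2-dimethoxyethenyl](methoxy)carbene}chromium | CO/C=C(\OC)C(OC)=[Cr](=C=O)(=C=O)(=C=O)(=C=O)=C=O | intermediate
20 | tricarbonyl(η6-21)chromium, zerovalent chromium on ring D (hapto bond written as a dot) | COc1cc(OC)c(Oc2cc(OC)c(Oc3cc(OC)c(Oc4cc(OC)c(OC)c(OC)c4O)c(OC)c3)c(OC)c2)c(OC)c1.[Cr](=C=O)(=C=O)=C=O | intermediate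
21 | 6-{4-[2,6-dimethoxy-4-(2,4,6-trimethoxyphenoxy)phenoxy]-2,6-dimethoxyphenoxy}-2,3,4-trimethoxyphenol (A–B–C–D phenol) | COc1cc(OC)c(Oc2cc(OC)c(Oc3cc(OC)c(Oc4cc(OC)c(OC)c(OC)c4O)c(OC)c3)c(OC)c2)c(OC)c1 | intermediate
22 | 4-(6-{4-[2,6-dimethoxy-4-(2,4,6-trimethoxyphenoxy)phenoxy]-2,6-dimethoxyphenoxy}-2,3,4-trimethoxyphenoxy)-2,6-dimethoxybenzaldehyde | COc1cc(OC)c(Oc2cc(OC)c(Oc3cc(OC)c(Oc4cc(OC)c(OC)c(OC)c4Oc5cc(OC)c(C=O)c(OC)c5)c(OC)c3)c(OC)c2)c(OC)c1 | intermediate
23 | 4-(6-{4-[2,6-dimethoxy-4-(2,4,6-trimethoxyphenoxy)phenoxy]-2,6-dimethoxyphenoxy}-2,3,4-trimethoxyphenoxy)-2,6-dimethoxyphenyl formate | COc1cc(OC)c(Oc2cc(OC)c(Oc3cc(OC)c(Oc4cc(OC)c(OC)c(OC)c4Oc5cc(OC)c(OC=O)c(OC)c5)c(OC)c3)c(OC)c2)c(OC)c1 | intermediate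
24 | 4-(6-{4-[2,6-dimethoxy-4-(2,4,6-trimethoxyphenoxy)phenoxy]-2,6-dimethoxyphenoxy}-2,3,4-trimethoxyphenoxy)-2,6-dimethoxyphenol (A–B–C–D–E phenol) | COc1cc(OC)c(Oc2cc(OC)c(Oc3cc(OC)c(Oc4cc(OC)c(OC)c(OC)c4Oc5cc(OC)c(O)c(OC)c5)c(OC)c3)c(OC)c2)c(OC)c1 | intermediate
25 | 4-bromo-2,6-dimethoxyphenol | COc1cc(Br)cc(OC)c1O | starting material
26 | (3,4,5-trimethoxyphenyl)boronic acid | COc1cc(B(O)O)cc(OC)c1OC | starting material
27 | 5-(4-bromo-2,6-dimethoxyphenoxy)-1,2,3-trimethoxybenzene | COc1cc(Br)cc(OC)c1Oc1cc(OC)c(OC)c(OC)c1 | intermediate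
28 | heptadeca-O-methyl ether of the target, chain A–O–B–O–C–O–D–O–E–O–F–O–G with all seventeen oxygens as OMe | COc1cc(OC)c(Oc2cc(OC)c(Oc3cc(OC)c(Oc4cc(OC)c(OC)c(OC)c4Oc5cc(OC)c(Oc6cc(OC)c(Oc7cc(OC)c(OC)c(OC)c7)c(OC)c6)c(OC)c5)c(OC)c3)c(OC)c2)c(OC)c1 | intermediate
29 | CNP0304148.0: A 2,4,6-trihydroxyphenoxy; B, C, E, F 3,5-dihydroxy-1,4-phenylenedioxy units, each bonded through O-4 to C-1 of the next ring; D 3,4,5-trihydroxy ring with the ring C oxygen on D1 and the ring E oxygen on D6; G 3,4,5-trihydroxyphenyl | Oc1cc(O)c(Oc2cc(O)c(Oc3cc(O)c(Oc4cc(O)c(O)c(O)c4Oc4cc(O)c(Oc5cc(O)c(Oc6cc(O)c(O)c(O)c6)c(O)c5)c(O)c4)c(O)c3)c(O)c2)c(O)c1 | target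

Total step count: 13. Longest linear sequence: 11 steps (steps 1, 2, 3, 4, 5, 6, 8, 9, 10, 12, 13); steps 7 and 11 are side branches.

Steps most likely to fail

Step 8. The donor-rich carbene complex may lose CO slowly, the electron-rich alkyne may insert without taking up CO (cyclopentannulation or furan formation), or the ynol ether may polymerise before it is consumed. The fallback sets out from 8 and comes back at 21 without organometallic chemistry. Commercial 5-fluoro-1,2,3-trimethoxybenzene is formylated (Cl2CHOMe, TiCl4, CH2Cl2, 0 °C, Rieche formylation) to 6-fluoro-2,3,4-trimethoxybenzaldehyde F1. The phenoxide of 8 displaces its fluoride ortho to the formyl group (Cs2CO3, DMF, 120 °C, SNAr) to give 6-{4-[2,6-dimethoxy-4-(2,4,6-trimethoxyphenoxy)phenoxy]-2,6-dimethoxyphenoxy}-2,3,4-trimethoxybenzaldehyde F2. Baeyer–Villiger oxidation with mCPBA gives the corresponding aryl formate F3, and methanolysis (K2CO3, MeOH) frees the D6 hydroxyl, which is 21.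

Step 12. C–O bond formation at the doubly ortho-substituted phenoxide may be slow, with reductive loss of bromine from 27 and oxidation of the phenoxide draining material. The fallback sets out from 24 and comes back at 28. A further SNAr with 2 (K2CO3, DMF, 110 °C) gives 4-[4-(6-{4-[2,6-dimethoxy-4-(2,4,6-trimethoxyphenoxy)phenoxy]-2,6-dimethoxyphenoxy}-2,3,4-trimethoxyphenoxy)-2,6-dimethoxyphenoxy]-2,6-dimethoxybenzaldehyde F4. Oxidation with mCPBA gives the hexamer aryl formate F5, and methanolysis gives the hexamer phenol F6. Chan–Lam coupling of this phenol with boronic acid 26 (Cu(OAc)2, pyridine, 4 Å MS, O2, CH2Cl2, rt) then attaches ring G and gives 28.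

Step 13. Cleavage may stop short among the seventeen methyl ethers, and the free polyphenol may oxidise during isolation. The fallback sets out from 28 and comes back at 29. After BBr3 and a methanol quench the crude polyphenol is not purified but acetylated (Ac2O, pyridine, DMAP) to the heptadecaacetate of the target F7, which is stable to air and silica gel and can be separated from under-cleaved material. Oxygen-free acid methanolysis (HCl in MeOH, Ar, rt) then releases 29.

Further compounds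
F1 | step 8 | 6-fluoro-2,3,4-trimethoxybenzaldehyde | COc1cc(F)c(C=O)c(OC)c1OC
F2 | step 8 | 6-{4-[2,6-dimethoxy-4-(2,4,6-trimethoxyphenoxy)phenoxy]-2,6-dimethoxyphenoxy}-2,3,4-trimethoxybenzaldehyde | COc1cc(OC)c(Oc2cc(OC)c(Oc3cc(OC)c(Oc4cc(OC)c(OC)c(OC)c4C=O)c(OC)c3)c(OC)c2)c(OC)c1
F3 | step 8 | 6-{4-[2,6-dimethoxy-4-(2,4,6-trimethoxyphenoxy)phenoxy]-2,6-dimethoxyphenoxy}-2,3,4-trimethoxyphenyl formate | COc1cc(OC)c(Oc2cc(OC)c(Oc3cc(OC)c(Oc4cc(OC)c(OC)c(OC)c4OC=O)c(OC)c3)c(OC)c2)c(OC)c1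
F4 | step 12 | 4-[4-(6-{4-[2,6-dimethoxy-4-(2,4,6-trimethoxyphenoxy)phenoxy]-2,6-dimethoxyphenoxy}-2,3,4-trimethoxyphenoxy)-2,6-dimethoxyphenoxy]-2,6-dimethoxybenzaldehyde | COc1cc(OC)c(Oc2cc(OC)c(Oc3cc(OC)c(Oc4cc(OC)c(OC)c(OC)c4Oc5cc(OC)c(Oc6cc(OC)c(C=O)c(OC)c6)c(OC)c5)c(OC)c3)c(OC)c2)c(OC)c1
F5 | step 12 | 4-[4-(6-{4-[2,6-dimethoxy-4-(2,4,6-trimethoxyphenoxy)phenoxy]-2,6-dimethoxyphenoxy}-2,3,4-trimethoxyphenoxy)-2,6-dimethoxyphenoxy]-2,6-dimethoxyphenyl formate | COc1cc(OC)c(Oc2cc(OC)c(Oc3cc(OC)c(Oc4cc(OC)c(OC)c(OC)c4Oc5cc(OC)c(Oc6cc(OC)c(OC=O)c(OC)c6)c(OC)c5)c(OC)c3)c(OC)c2)c(OC)c1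
F6 | step 12 | 4-[4-(6-{4-[2,6-dimethoxy-4-(2,4,6-trimethoxyphenoxy)phenoxy]-2,6-dimethoxyphenoxy}-2,3,4-trimethoxyphenoxy)-2,6-dimethoxyphenoxy]-2,6-dimethoxyphenol | COc1cc(OC)c(Oc2cc(OC)c(Oc3cc(OC)c(Oc4cc(OC)c(OC)c(OC)c4Oc5cc(OC)c(Oc6cc(OC)c(O)c(OC)c6)c(OC)c5)c(OC)c3)c(OC)c2)c(OC)c1
F7 | step 13 | heptadecaacetate of 29 (every hydroxyl as acetate) | CC(=O)Oc1cc(OC(C)=O)c(Oc2cc(OC(C)=O)c(Oc3cc(OC(C)=O)c(Oc4cc(OC(C)=O)c(OC(C)=O)c(OC(C)=O)c4Oc5cc(OC(C)=O)c(Oc6cc(OC(C)=O)c(Oc7cc(OC(C)=O)c(OC(C)=O)c(OC(C)=O)c7)c(OC(C)=O)c6)c(OC(C)=O)c5)c(OC(C)=O)c3)c(OC(C)=O)c2)c(OC(C)=O)c1
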